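## Retrosynthetic overview
- Target ⇒ acylation of the equatorial 8‑OH. The axial 9α‑tiglate comes from a 9β‑alcohol by inversion, with participation of an 8‑O‑tigloyl group.
- C6 carries a sacrificial OH that is removed by radical deoxygenation. C2=O is carried as a silyl enol ether.
- Key step (both carbocycles in one flask): an acyclic 2‑silyloxydiene and tiglaldehyde undergo a Diels–Alder reaction (C3–C4, C5–C10; ring A). A carbonyl‑ene closure follows (C6–C7; ring B) and creates the isopropenyl group.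
- The diene comes from prenal by syn‑alkoxyallylboration (C8, C9), tigloylation, cross metathesis with methyl vinyl ketone and silylation.
- Ring order: A, then B, in the same operation.

Assumption: allyl methoxymethyl ether and (R)‑2‑methylbutanoic acid are catalogue items. Positions follow eremophilane numbering: ring A = C1–C5, C10; ring B = C5–C10; methyls on C4 and C5; isopropenyl on C7. β is the face of the C5 methyl.

## Route

Step 1
Reactants: 1 3‑(methoxymethoxy)prop‑1‑ene; 2 3‑methylbut‑2‑enal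
Product: 6 (3R,4R)‑3‑(methoxymethoxy)‑6‑methylhepta‑1,5‑dien‑4‑ol, via allyllithium 3 (not isolated), via allylborane 4 (not isolated), via borinate 5 (not isolated)
Conditions: s‑BuLi, THF, −78 °C; (−)‑Ipc2BOMe; BF3·OEt2; 2, −78 °C; then NaOH, H2O2, 0 °C → rt
Reagents that add atoms: none
Why: Brown γ‑alkoxyallylboration through a closed Zimmerman–Traxler chair, in which the Z‑allylborane gives the syn C8/C9 pair and the isopinocampheyl groups from (+)‑α‑pinene set C8 as R; C9 is deliberately made opposite to the target so that it steers step 5, and it is corrected in step 9.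

Step 2
Reactants: 6; 7 tiglic acid, (E)‑2‑methylbut‑2‑enoic acid
Product: 8 (3R,4R)‑3‑(methoxymethoxy)‑6‑methylhepta‑1,5‑dien‑4‑yl (E)‑2‑methylbut‑2‑enoate
Conditions: DCC, DMAP (cat.), CH2Cl2, 0 °C → rt
Reagents that add atoms: none
Why: Steglich esterification of the only free hydroxyl (O8) with no stereocentre touched; this tiglate is the group that ends up on O9.

Step 3
Reactants: 8; 9 but‑3‑en‑2‑one
Product: 10 (3E,5R,6R)‑5‑(methoxymethoxy)‑8‑methyl‑2‑oxonona‑3,7‑dien‑6‑yl (E)‑2‑methylbut‑2‑enoate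
Conditions: second‑generation Hoveyda–Grubbs catalyst (5 mol %), 9 (4 equiv), CH2Cl2, 40 °C
Reagents that add atoms: none
Why: Olefin cross metathesis of the terminal vinyl group with an electron‑poor partner gives the E‑enone, while the trisubstituted alkene and the tiglate are too hindered to react.

Step 4
Reactants: 10
Product: 11 (3E,5R,6R)‑2‑(tert‑butyldimethylsilyloxy)‑5‑(methoxymethoxy)‑8‑methylnona‑1,3,7‑trien‑6‑yl (E)‑2‑methylbut‑2‑enoate
Conditions: TBSOTf, Et3N, CH2Cl2, 0 °C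
Reagents that add atoms: tert‑butyldimethylsilyl trifluoromethanesulfonate, CC(C)(C)[Si](C)(C)OS(=O)(=O)C(F)(F)F
Why: Soft enolisation of the methyl ketone on its CH3 side gives the cross‑conjugated 2‑silyloxy‑1,3‑diene without touching C9–H.

Step 5
Reactants: 11; 12 tiglaldehyde, (E)‑2‑methylbut‑2‑enal
Product: 14 (4S,5R,6S,7S,8R,9R,10S)‑2‑(tert‑butyldimethylsilyloxy)‑6‑hydroxy‑9‑(methoxymethoxy)eremophila‑1,11‑dien‑8‑yl (E)‑2‑methylbut‑2‑enoate (cis‑fused), via Diels–Alder adduct 13 (not isolated)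
Conditions: 12 (1.5 equiv), Me2AlCl (2.5 equiv), CH2Cl2, −78 → −20 °C, one flask; aq. NaHCO3
Reagents that add atoms: none
Why: Proposed new method: one Lewis acid first drives a normal‑demand Diels–Alder reaction (nucleophilic C3 of the silyloxydiene bonds to the enal β‑carbon C4, the E‑enal geometry becomes the cis C4/C5 methyls, the endo formyl group puts C6 cis to C9 and so gives the cis ring fusion, and the diene face is chosen by C9 with C8 anti, OMOM inside and H outside), and it then activates the new neopentyl aldehyde 13 for a type 1 intramolecular carbonyl‑ene reaction through an all‑equatorial chair in which allylic 1,3‑strain holds H8 in the alkene plane, setting C7 trans to O8 and turning the isobutenyl unit into the isopropenyl group; the closest known reaction types are Lewis‑acid Diels–Alder reactions of 2‑silyloxydienes with hindered enals and the Me2AlCl ene cyclisation of citronellal to isopulegol.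

Step 6
Reactants: 14
Product: 15 6‑O‑(imidazol‑1‑ylthiocarbonyl) derivative of 14 (all stereocentres as in 14)
Conditions: 1,1'‑thiocarbonyldiimidazole, DMAP, toluene, 90 °C
Reagents that add atoms: 1,1'‑thiocarbonyldiimidazole, S=C(n1ccnc1)n1ccnc1
Why: Base‑free thioacylation (first half of the Barton–McCombie sequence) of the only free OH avoids an alkoxide that could pull the tiglate from O8 to O6.

Step 7
Reactants: 15
Product: 16 (4S,5R,7R,8R,9R,10S)‑2‑(tert‑butyldimethylsilyloxy)‑9‑(methoxymethoxy)eremophila‑1,11‑dien‑8‑yl (E)‑2‑methylbut‑2‑enoate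
Conditions: Bu3SnH, AIBN (cat.), toluene, 100 °C
Reagents that add atoms: none
Why: Barton–McCombie deoxygenation, in which the secondary C6 radical has no fast cyclisation or β‑scission channel and is simply reduced to CH2, erasing the auxiliary C6 centre.

Step 8
Reactants: 16
Product: 17 (4S,5R,7R,8R,9R,10S)‑9‑hydroxy‑2‑oxoeremophil‑11‑en‑8‑yl (E)‑2‑methylbut‑2‑enoate (8α‑tiglate, 9β‑OH, both equatorial)
Conditions: 3 M aq. HCl, THF, 40 °C
Reagents that add atoms: none
Why: Acid hydrolysis of the MOM acetal and the silyl enol ether in one operation; protonation at C1 creates no stereocentre and no C–O bond at C8 or C9 is broken.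

Step 9
Reactants: 17
Product: 20 (4S,5R,7R,8R,9S,10S)‑8‑hydroxy‑2‑oxoeremophil‑11‑en‑9‑yl (E)‑2‑methylbut‑2‑enoate (9α‑tiglate axial, 8α‑OH equatorial), via triflate 18 (not isolated), via dioxolanylium triflate 19 (not isolated)
Conditions: Tf2O, pyridine, CH2Cl2, −20 → 0 °C; then H2O, 45 °C
Reagents that add atoms: water, O
Why: Winstein‑type neighbouring‑group participation, in which the carbonyl oxygen of the 8α‑tiglate displaces the 9β‑triflate from the α face and inverts C9 to the target configuration; water then opens the cis‑fused 1,3‑dioxolan‑2‑ylium ion through its ortho acid to leave the ester on the axial oxygen (O9) and free the equatorial 8‑OH, as known for triflate inversions next to esters in pyranosides.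

Step 10
Reactants: 20; 21 (R)‑2‑methylbutanoic acid
Product: 22 target, (4S,5R,7R,8R,9S,10S)‑8‑[(2R)‑2‑methylbutanoyloxy]‑2‑oxoeremophil‑11‑en‑9‑yl (E)‑2‑methylbut‑2‑enoate
Conditions: DCC, DMAP (cat.), CH2Cl2, −10 °C
Reagents that add atoms: none
Why: Steglich esterification of the unhindered equatorial 8‑OH is faster at low temperature than tiglate migration, and the acid brings its own R centre unchanged.

## Compound list
1 | 3‑(methoxymethoxy)prop‑1‑ene | C=CCOCOC | starting material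
2 | 3‑methylbut‑2‑enal | CC(C)=CC=O | starting material
3 | (Z)‑3‑(methoxymethoxy)allyllithium | [Li]C/C=C\OCOC | intermediate
4 | (Z)‑3‑(methoxymethoxy)allyl‑diisopinocampheylborane | COCO/C=C\CB([C@@H]1C[C@@H]2C[C@H]([C@H]1C)C2(C)C)[C@@H]1C[C@@H]2C[C@H]([C@H]1C)C2(C)C | intermediate
5 | diisopinocampheylborinate of 6 | C=C[C@@H](OCOC)[C@H](OB([C@@H]1C[C@@H]2C[C@H]([C@H]1C)C2(C)C)[C@@H]1C[C@@H]2C[C@H]([C@H]1C)C2(C)C)C=C(C)C | intermediate
6 | (3R,4R)‑3‑(methoxymethoxy)‑6‑methylhepta‑1,5‑dien‑4‑ol | C=C[C@@H](OCOC)[C@H](O)C=C(C)C | intermediate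
7 | tiglic acid | C/C=C(\C)C(=O)O | starting material
8 | tiglate of 6 | C=C[C@@H](OCOC)[C@H](OC(=O)/C(C)=C/C)C=C(C)C | intermediate
9 | but‑3‑en‑2‑one | C=CC(C)=O | starting material
10 | E‑enone | CC(=O)/C=C/[C@@H](OCOC)[C@H](OC(=O)/C(C)=C/C)C=C(C)C | intermediate
11 | 2‑silyloxydiene | C=C(O[Si](C)(C)C(C)(C)C)/C=C/[C@@H](OCOC)[C@H](OC(=O)/C(C)=C/C)C=C(C)C | intermediate
12 | tiglaldehyde | C/C=C(\C)C=O | starting material
13 | (1R,2S,6S)‑4‑(tert‑butyldimethylsilyloxy)‑1,6‑dimethyl‑2‑[(1R,2R)‑1‑(methoxymethoxy)‑4‑methyl‑2‑(tigloyloxy)pent‑3‑enyl]cyclohex‑3‑ene‑1‑carbaldehyde | O=C[C@@]1(C)[C@H](C=C(O[Si](C)(C)C(C)(C)C)C[C@@H]1C)[C@@H](OCOC)[C@H](OC(=O)/C(C)=C/C)C=C(C)C | intermediate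
14 | cis‑decalin with 6α‑OH | C=C(C)[C@H]1[C@H](O)[C@@]2(C)[C@H](C=C(O[Si](C)(C)C(C)(C)C)C[C@@H]2C)[C@@H](OCOC)[C@@H]1OC(=O)/C(C)=C/C | intermediate
15 | 6‑O‑imidazolylthiocarbonyl derivative | C=C(C)[C@H]1[C@H](OC(=S)n3ccnc3)[C@@]2(C)[C@H](C=C(O[Si](C)(C)C(C)(C)C)C[C@@H]2C)[C@@H](OCOC)[C@@H]1OC(=O)/C(C)=C/C | intermediate
16 | 6‑deoxy decalin | C=C(C)[C@H]1C[C@@]2(C)[C@H](C=C(O[Si](C)(C)C(C)(C)C)C[C@@H]2C)[C@@H](OCOC)[C@@H]1OC(=O)/C(C)=C/C | intermediate
17 | 9β‑hydroxy‑8α‑tiglate ketone | C=C(C)[C@H]1C[C@@]2(C)[C@H](CC(=O)C[C@@H]2C)[C@@H](O)[C@@H]1OC(=O)/C(C)=C/C | intermediate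
18 | 9β‑triflate | C=C(C)[C@H]1C[C@@]2(C)[C@H](CC(=O)C[C@@H]2C)[C@@H](OS(=O)(=O)C(F)(F)F)[C@@H]1OC(=O)/C(C)=C/C | intermediate
19 | 8α,9α‑fused 1,3‑dioxolan‑2‑ylium triflate | C=C(C)[C@H]1C[C@@]2(C)[C@H](CC(=O)C[C@@H]2C)[C@@H]3OC(/C(C)=C/C)=[O+][C@H]13.[O-]S(=O)(=O)C(F)(F)F | intermediate
20 | 9α‑tiglate‑8α‑ol ketone | C=C(C)[C@H]1C[C@@]2(C)[C@H](CC(=O)C[C@@H]2C)[C@H](OC(=O)/C(C)=C/C)[C@@H]1O | intermediate
21 | (R)‑2‑methylbutanoic acid | O=C(O)[C@H](C)CC | starting material
22 | CNP0312791.1 | C=C(C)[C@H]1C[C@@]2(C)[C@H](CC(=O)C[C@@H]2C)[C@H](OC(=O)/C(C)=C/C)[C@@H]1OC(=O)[C@H](C)CC | target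

## Step count and risks
Total steps: 10. Longest linear sequence: 10 (1/2 → 22).

**Most likely to fail: step 5.** The threats are Mukaiyama aldol addition instead of cycloaddition, ionisation of the allylic tiglate, and a slow ene stage.
- The fallback sets out from 13, obtained by quenching the cycloaddition cold at −78 °C, and replaces the polar ring B closure by a radical one that never puts oxygen on C6.
- NaBH4 in MeOH gives the neopentyl alcohol F1.
- I2, PPh3 and imidazole give the neopentyl iodide F2.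
- A Heck‑type alkyl radical cyclisation (Pd(PPh3)4, 1,2,2,6,6‑pentamethylpiperidine, benzene, 110 °C) joins C6 to C7. It ends by β‑hydride loss to the isopropenyl group.
- The route is rejoined at 16, so steps 6 and 7 are skipped.

**Second: step 9.** The backside attack takes place in the concave pocket beside C4.
- The fallback sets out from 17 and sets C9 by hydride delivery from the convex β face.
- Dess–Martin periodinane gives the 2,9‑dione F4.
- HC(OMe)3 and CeCl3·7H2O in MeOH ketalise only the unhindered C2 carbonyl, giving the dimethyl ketal F5.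
- LiBH(s‑Bu)3 at −78 °C attacks C9 equatorially to give the axial 9α‑alcohol F6.
- Dilute aqueous acid gives the keto alcohol F7.
- K2CO3 in MeOH removes the misplaced tiglate to give the cis‑diol F8.
- 21 with DCC and DMAP acylates the equatorial O8, giving the monoester F9.
- 7, activated as its 2,4,6‑trichlorobenzoyl mixed anhydride with DMAP in warm toluene, acylates O9.
- The route is rejoined at 22.

**Third: step 6.** The C6 hydroxyl lies between the quaternary C5 and the branched C7 and may resist thioacylation.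
- The fallback sets out from 14 and uses a small, very reactive acylating agent and a different radical chemistry.
- Trifluoroacetic anhydride and pyridine give the trifluoroacetate F3.
- Ph2SiH2 and (t‑BuO)2 at 140 °C cleave its C6–O bond by silyl radical addition to the ester carbonyl.
- The route is rejoined at 16.

## Further compounds
F1 | step 5 | neopentyl alcohol from 13 (C6H2OH) | OC[C@@]1(C)[C@H](C=C(O[Si](C)(C)C(C)(C)C)C[C@@H]1C)[C@@H](OCOC)[C@H](OC(=O)/C(C)=C/C)C=C(C)C
F2 | step 5 | neopentyl iodide (C6H2I) | IC[C@@]1(C)[C@H](C=C(O[Si](C)(C)C(C)(C)C)C[C@@H]1C)[C@@H](OCOC)[C@H](OC(=O)/C(C)=C/C)C=C(C)C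
F3 | step 6 | 6‑O‑trifluoroacetate of 14 | C=C(C)[C@H]1[C@H](OC(=O)C(F)(F)F)[C@@]2(C)[C@H](C=C(O[Si](C)(C)C(C)(C)C)C[C@@H]2C)[C@@H](OCOC)[C@@H]1OC(=O)/C(C)=C/C
F4 | step 9 | 2,9‑dione with 8α‑tiglate | C=C(C)[C@H]1C[C@@]2(C)[C@H](CC(=O)C[C@@H]2C)C(=O)[C@@H]1OC(=O)/C(C)=C/C
F5 | step 9 | C2 dimethyl ketal of F4 | C=C(C)[C@H]1C[C@@]2(C)[C@H](CC(OC)(OC)C[C@@H]2C)C(=O)[C@@H]1OC(=O)/C(C)=C/C
F6 | step 9 | 9α‑alcohol of the ketal | C=C(C)[C@H]1C[C@@]2(C)[C@H](CC(OC)(OC)C[C@@H]2C)[C@H](O)[C@@H]1OC(=O)/C(C)=C/C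
F7 | step 9 | 9α‑hydroxy‑8α‑tiglate ketone | C=C(C)[C@H]1C[C@@]2(C)[C@H](CC(=O)C[C@@H]2C)[C@H](O)[C@@H]1OC(=O)/C(C)=C/C
F8 | step 9 | 8α,9α‑diol ketone | C=C(C)[C@H]1C[C@@]2(C)[C@H](CC(=O)C[C@@H]2C)[C@H](O)[C@@H]1O
F9 | step 9 | 8α‑[(R)‑2‑methylbutanoate]‑9α‑ol ketone | C=C(C)[C@H]1C[C@@]2(C)[C@H](CC(=O)C[C@@H]2C)[C@H](O)[C@@H]1OC(=O)[C@H](C)CC
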